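The numbers in the tables were computed from invented constants; scatter was added.

A closed, stirred vessel at fixed temperature holds substrate, partner and a little free catalyst, and in the earlier runs product stops rising while substrate remains. The next run must raise either partner or catalyst.

| flask | substrate | partner | free catalyst | remark |
|---|---|---|---|---|
| theta | 0.35 M | 0.80 equiv | 0.5 mol% | run made earlier |
| epsilon | 0.35 M | 0.80 equiv | 0.75 mol% | run made earlier |
| gamma | 0.70 M | 0.80 equiv | 1 mol% | run made earlier |
| flask | 0.35 M | 0.800 equiv | 1 mol% |  |

- theta (time / min: product / %): 15.0: 3.7; 40.0: 4.5; 80.0: 6.6; 120: 8.3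
- epsilon (time / min: product / %): 10.0: 3.6; 20.0: 5.7; 50.0: 9.3; 120: 9.5
- gamma (time / min: product / %): 30.0: 14.2; 60.0: 18.9; 90.0: 19.2; 120: 20.2

(scatter of a reading: 1 percentage point)

- candidate steps: catalyst intermediate C <-> catalyst intermediate D; partner + catalyst intermediate B -> catalyst intermediate C; catalyst intermediate D -> free catalyst + product; partner -> decomposed reagent; substrate + free catalyst <-> catalyst intermediate A; catalyst intermediate A -> catalyst intermediate B

- factor on the rate of making product when 10% of the substrate are converted if partner is charged twice over
- factor on the rate when 10% of the substrate are converted if free catalyst is charged at 10 mol% instead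

We read the flat ends as a race. Partner decomposes by itself, while catalyst intermediate B takes it up, and we assume each taken partner gives one product and that capture goes with [catalyst]. The share of partner captured is then the final product over the equivalents charged. We define the capture odds per catalyst as partner captured over partner decomposed, divided by [catalyst]. We read each run's final product as the mean of its last two readings, since the rises between them (1.7 percentage points in theta, 0.2 points in epsilon, 1 point in gamma) are of the size of the scatter of a reading, 1 point.

theta: share 9.31%, odds 0.103, [catalyst] 1.75 mM, per catalyst 58.7 M⁻¹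

epsilon: share 11.7%, odds 0.133, [catalyst] 2.62 mM, per catalyst 50.7 M⁻¹

gamma: share 24.6%, odds 0.327, [catalyst] 7.00 mM, per catalyst 46.7 M⁻¹

We carry the mean of these three readings, the capture odds per catalyst 52.0 M⁻¹.

flask: odds 0.182, final product 12.3%

10 mol% catalyst: odds 1.82, final product 51.6%

Decomposition wins in the flask, but capture wins at the higher loading. Doubling partner leaves the odds unchanged if both routes are first order in it. So we charge catalyst. Taking rate as catalyst times surviving partner, the partner left at 10% conversion gives our own factors:

left: flask 18.9%, doubled partner 59.4%, more catalyst 80.6%

dbl 6.30, ratio 42.8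

The forecast says 6 (3 to 15) and 35 (12 to 80), lower than ours, on the view that “the partner is dying by first-order decomposition”.

The simulation gives 3.30 and 27.5, lower than the forecast  and lower still than our factors .

    catalyst intermediate C ⇌ catalyst intermediate D (K = 0.730, k = 4.70 min⁻¹)
    partner + catalyst intermediate B → catalyst intermediate C (k = 3.70 M⁻¹ min⁻¹)
    catalyst intermediate D → free catalyst + product (k = 68.0 min⁻¹)
    partner → decomposed reagent (k = 0.0570 min⁻¹)
    substrate + free catalyst ⇌ catalyst intermediate A (K = 2.10 M⁻¹, k = 1300 M⁻¹ min⁻¹)
    catalyst intermediate A → catalyst intermediate B (k = 6.60 min⁻¹)

In the flask at 0.171 h, partner went to decomposed reagent 5.9 times as fast as to catalyst intermediate C, which is odds of 0.169 beside our 0.182, and at 2.00 h it holds product at 11.8% with partner at 0.025%. With 10 mol% catalyst the capture odds per catalyst give 1.82, and at 10% conversion catalyst intermediate C stands at 11.5% of the catalyst, against 4.13% in the flask.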